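Compound numbers are those of the steps below. Germacrane numbering is used throughout: ring C1–C10, C11–C13 on C7, C14 on C10, C15 on C4.

## The problem

The target 36 is a germacrane bis-lactone. Its ten-membered carbocycle (C1–C10) is bridged by a butenolide (C15 on C4, ring oxygen on C6, alkene C4=C5, trans within the carbocycle) and by an α-methylene-γ-lactone (C11–C13 on C7, ring oxygen on C8). It also carries a ring-cis C9=C10 alkene with the C14 hydroxymethyl group and an isobutyrate on C3. A ten-membered ring with one trans and one cis trisubstituted alkene is hard to close end to end, so the origin of the carbocycle is the central question. There are four stereocentres: the contiguous C6–C7–C8 triad and the isolated C3. C8, as a silylated allylic carbinol, can direct C7 through allylic strain and the ring relays this to C6; C3 is cut off from the triad by the sp2 carbons C4 and C5 and needs its own reagent control. The methylene lactone is a Michael acceptor, C6–H of the butenolide is acidic, the C3 ester sits β to the butenolide α-carbon and the C14 alcohol is allylic, so these groups must appear late and under mild conditions. The enabling feature is the array O6–C6–C7–C11(=C13): C6 carries oxygen and is γ to the C15 carbonyl, and C7 carries a 2-propenyl unit. This is the homoallylic alcohol pattern left by a [2,3]-Wittig shift, and the same C6 oxygen is placed to close the butenolide onto C15.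

## Retrosynthesis

**End game (36 back to 29).** The Si–O14 bond is cut last (35), because the free allylic alcohol next to two unsaturated lactones is the most fragile array. The C3 ester is cut next (34): it is put on after all anionic and oxidative chemistry, since an acyloxy group β to an enolisable position would eliminate. The C12–O8 lactone bond is then opened to the 1,4-diol of triol 31. An acrylate could not survive the anionic key step, so C12 travels as a protected allylic alcohol and the methylene lactone is formed by oxidative lactonisation. Triol 31 comes from 30 and 29 by deprotection. The forward demand is oxidation of one primary allylic alcohol beside two secondary ones.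

**Key disconnection (29 back to 26).** C6–C7 and O6–C15 are cut and O6–C13 is re-formed, giving the 13-membered 6-oxa dienoate 26. Against the neighbouring cuts (C3–C4, C9=C10, C4=C5), this one avoids end-to-end closure of the ten-membered ring. Its precursor holds only two stereocentres (C3, C8), and the butenolide closes by itself once the C6 alkoxide is released. The forward reaction needs a Z enoate (C6 cis to the ester), a ring-cis C7=C11 bond and a bulky O8 substituent.

**Enoate (26 back to 23).** The C4–C15 bond is cut. A Z α-(1-silyloxyalkyl) enoate is not accessible by olefination: the required β-oxygenated α-phosphono ester cannot be made by aldol addition, which olefinates instead, and it would eliminate on deprotonation. A Z enoate with a free C6 hydroxyl would lactonise, so O6 must already be an ether. The ester is therefore put on a ring alkyne: hydroxyl-directed trans-hydrostannation of 23 gives 24, methoxycarbonylation gives 25 and silylation gives 26. The geometry follows from the mechanism.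

**Ring closure (23 back to 20).** The C3–C4 bond is cut: an alkynylchromium adds to the C3 aldehyde of 20 to give 21. Closure at O6 would need extra differentiation of hydroxyls; closure at C4≡C5 by alkyne metathesis is kept in reserve. C3 is then set by oxidation to ynone 22 and catalyst-controlled reduction, not by macrocyclic diastereoselection. The precursor 20 is acyclic with one stereocentre.

**Ether arm (20 back to 14).** O6–C6 is cut (propargylation of 16 to 18, then 19) and C11–C13 is cut (hydroxymethyl transfer to vinyl iodide 14). Attaching C13 through the iodide decides which CH2O arm on C11 is cis to C8, which a ketone olefination cannot do. The C12 oxygen is a PMB ether, which cannot migrate between the two arms.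

**C8 and C7=C11 (14 back to 9 and 10).** The C7–C8 bond is cut to enal 9 and propargyl ether 10. Asymmetric alkynylation sets C8 in 11. Hydroxyl-directed trans-hydroalumination and iodination (13) turn the alkyne into the geometrically defined C11 iodide. Addition of a preformed trisubstituted vinyl metal would need a stereodefined iodide that is not readily available and gives less reliable control at a divinyl carbinol.

**West part (9 back to 1 and 5).** C10–C1 is cut by B-alkyl Suzuki–Miyaura coupling of iodide 4 with the borane 7 from allyl pivalate 6, giving 8 and, after oxidation, 9. Iodide 4 comes from but-2-yne-1,4-diol 1 through 2 by the same directed hydroalumination, which fixes the C9=C10 geometry. The pivalate is chosen because the hydride of step 7 removes it without a separate step.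

## Roads not taken

**Alternative 1:** The cut is C3–C4. The seco aldehyde A2, an α-iodobutenolide with both lactones in place, would be closed with CrCl2 and catalytic NiCl2 to the C3 carbinol A1.
- Merits: the route is convergent, the chromium chemistry tolerates lactones, and only acylation and desilylation follow. That end game is three steps shorter than the one chosen here, and no new reaction is needed.
- Weak points: the ten-membered ring is closed end to end. The α-chromio butenolide is a poor nucleophile, and divalent chromium can reduce the iodide or the methylene lactone. C3 is set in the cyclisation with no reagent control, and correcting it by oxidation and reduction would pass through a 2-acylbutenolide that epimerises at C6. A2 also needs the whole C6–C7–C8 triad built beforehand.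
- Comparison: the chosen plan sets against this a ring contraction, two stereocentres made from one, and C3 fixed by a catalyst before the key step.

**Alternative 2:** The cut is C9=C10, masked as a sulfone. The 11-membered sulfone A4 would undergo Ramberg–Bäcklund contraction (KOH, CCl4, tert-butanol) to the triene A3.
- Merits: this is also a contraction, the thiacycle is easy to close, and the reaction type is established. In precedent it is ahead of the chosen key step.
- Weak points: the new alkene is trisubstituted and must be ring-cis, and episulfone extrusion gives no dependable control of that. The α-sulfonyl anion at C10 can expel the C14 silyloxy group. Dichlorocarbene and hydroxide meet a free C8 hydroxyl β to the sulfone. A3 still lacks both lactones and all four stereocentres must be set beforehand.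
- Comparison: the chosen plan offers the creation of C6 and C7 and closure of the butenolide in the key step, and a fallback of known type.

**Alternative 3:** The cut is C4=C5. The 11-membered macrolactone A6 would undergo transannular ring-closing metathesis with a second-generation Hoveyda–Grubbs catalyst to A5, the C14 silyl ether of the target.
- Merits: A5 is one step from 36, clearly better than the five steps after the key step here. Butenolide formation by metathesis of acrylates is known.
- Weak points: the reaction must join a 1,1-disubstituted electron-poor alkene to a vinyl group across the ring and leave a trans trisubstituted alkene in a ten-membered ring. The product is more strained than A6. The methylene lactone is a second acrylate that invites cross-metathesis. A6 needs all four stereocentres, the isobutyrate and the methylene lactone carried through a macrolactonisation.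
- Comparison: the chosen plan is longer after the key step but asks much less of the precursor and does not rely on forming a strained ring against equilibrium.

Key step: step 19

Assumption: compounds 10, 15 and 17 are taken as commercial, and the sense of induction of the two asymmetric catalysts is taken from their behaviour with enals and with alkyl alkynyl ketones.

## Route

Step 1
Reactants: 1 but-2-yne-1,4-diol
Product: 2 4-(tert-butyldiphenylsilyloxy)but-2-yn-1-ol
Conditions: NaH (1 equiv), THF, 0 °C; TBDPSCl; diol in excess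
Reagents that add atoms: tert-butyl(chloro)diphenylsilane, CC(C)(C)[Si](Cl)(c1ccccc1)c1ccccc1
Why: Monosilylation of a symmetric diol through its monosodium alkoxide; excess diol suppresses the bis-ether.

Step 2
Reactants: 2 4-(tert-butyldiphenylsilyloxy)but-2-yn-1-ol
Product: 4 (Z)-4-(tert-butyldiphenylsilyloxy)-3-iodobut-2-en-1-ol, via cyclic sodium vinylalanate 3 (not isolated)
Conditions: NaAlH2(OCH2CH2OMe)2, THF, 0 °C to rt; then I2, −78 °C
Reagents that add atoms: iodine, II
Why: Hydroxyl-directed trans-hydroalumination of a propargylic alcohol delivers hydride to C9 and leaves aluminium on C10 cis to C8 in a five-membered chelate; iodinolysis with retention gives the Z iodide and fixes the later ring-cis C9=C10 geometry.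

Step 3
Reactants: 5 prop-2-en-1-ol
Product: 6 prop-2-en-1-yl 2,2-dimethylpropanoate
Conditions: t-BuCOCl, pyridine, CH2Cl2, 0 °C to rt
Reagents that add atoms: pivaloyl chloride, CC(C)(C)C(Cl)=O
Why: Simple acylation; the pivalate survives hydroboration, coupling and alkynylation and is removed by the hydride of step 7.

Step 4
Reactants: 6 prop-2-en-1-yl 2,2-dimethylpropanoate; 4 (Z)-4-(tert-butyldiphenylsilyloxy)-3-iodobut-2-en-1-ol
Product: 8 (E)-4-[(tert-butyldiphenylsilyloxy)methyl]-6-hydroxyhex-4-en-1-yl 2,2-dimethylpropanoate, via B-alkyl-9-borabicyclononane 7 (not isolated)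
Conditions: 9-BBN, THF, 0 °C to rt; then 4, PdCl2(dppf) (cat.), AsPh3, Cs2CO3, DMF/H2O, rt
Reagents that add atoms: none
Why: Anti-Markovnikov hydroboration puts boron on C1; B-alkyl Suzuki–Miyaura coupling forms C10–C1 with retention, so C1 is cis to C8.

Step 5
Reactants: 8 (E)-4-[(tert-butyldiphenylsilyloxy)methyl]-6-hydroxyhex-4-en-1-yl 2,2-dimethylpropanoate
Product: 9 (E)-4-[(tert-butyldiphenylsilyloxy)methyl]-6-oxohex-4-en-1-yl 2,2-dimethylpropanoate
Conditions: MnO2, CH2Cl2, rt
Reagents that add atoms: none
Why: MnO2 oxidises only the allylic alcohol; neutral heterogeneous conditions should leave the geometry of the β,β-disubstituted enal intact.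

Step 6
Reactants: 9 (E)-4-[(tert-butyldiphenylsilyloxy)methyl]-6-oxohex-4-en-1-yl 2,2-dimethylpropanoate; 10 1-methoxy-4-[(prop-2-yn-1-yloxy)methyl]benzene
Product: 11 (4E,6R)-4-[(tert-butyldiphenylsilyloxy)methyl]-6-hydroxy-9-(4-methoxybenzyloxy)non-4-en-7-yn-1-yl 2,2-dimethylpropanoate
Conditions: Me2Zn, ProPhenol (cat.; enantiomer directing Si-face attack), Ph3PO (cat.), toluene, 0 °C
Reagents that add atoms: none
Why: Catalytic asymmetric alkynylation of an enal by a dinuclear zinc–ProPhenol alkynylzinc species; the ligand controls the aldehyde face and addition to the Si face gives the 8R carbinol.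

Step 7
Reactants: 11 (4E,6R)-4-[(tert-butyldiphenylsilyloxy)methyl]-6-hydroxy-9-(4-methoxybenzyloxy)non-4-en-7-yn-1-yl 2,2-dimethylpropanoate
Product: 13 (2Z,4R,5E)-6-[(tert-butyldiphenylsilyloxy)methyl]-2-iodo-1-(4-methoxybenzyloxy)nona-2,5-diene-4,9-diol, via cyclic disodium vinylalanate 12 (not isolated)
Conditions: NaAlH2(OCH2CH2OMe)2 (excess), THF, 0 °C to rt; then I2, −78 °C
Reagents that add atoms: iodine, II
Why: A second hydroxyl-directed trans-hydroalumination and iodination puts H on C7 and iodine on C11 cis to C8, fixing the ring-cis C7=C11 geometry; the same hydride cleaves the pivalate reductively.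

Step 8
Reactants: 13 (2Z,4R,5E)-6-[(tert-butyldiphenylsilyloxy)methyl]-2-iodo-1-(4-methoxybenzyloxy)nona-2,5-diene-4,9-diol
Product: 14 4,9-bis(triethylsilyl) ether of 13
Conditions: Et3SiCl, imidazole, DMF, 0 °C to rt
Reagents that add atoms: chlorotriethylsilane, CC[Si](Cl)(CC)CC
Why: Silylation of both hydroxyls; the secondary ether at C8 is the control element of the key step and the primary ether at C3 is a latent aldehyde.

Step 9
Reactants: 14 4,9-bis(triethylsilyl) ether of 13; 15 (tributylstannyl)methanol
Product: 16 (2E,4R,5E)-6-[(tert-butyldiphenylsilyloxy)methyl]-2-[(4-methoxybenzyloxy)methyl]-4,9-bis(triethylsilyloxy)nona-2,5-dien-1-ol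
Conditions: Pd(PPh3)4 (cat.), 1,4-dioxane, 90 °C
Reagents that add atoms: none
Why: Stille coupling transfers the hydroxymethyl group (C13) to the vinyl iodide with retention, so C13 is cis to C8 and the PMB-bearing C12 is trans.

Step 10
Reactants: 16 (2E,4R,5E)-6-[(tert-butyldiphenylsilyloxy)methyl]-2-[(4-methoxybenzyloxy)methyl]-4,9-bis(triethylsilyloxy)nona-2,5-dien-1-ol; 17 3-bromoprop-1-yne
Product: 18 O13-propargyl ether of 16
Conditions: NaH, 17 (excess), Bu4NI (cat.), THF, 0 °C
Reagents that add atoms: none
Why: Williamson etherification of the primary allylic alkoxide installs O6–C6 and the C4–C5 alkyne; excess electrophile at low temperature should outrun silyl transfer from O8.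

Step 11
Reactants: 18 O13-propargyl ether of 16
Product: 19 O13-(3-iodoprop-2-ynyl) ether
Conditions: N-iodosuccinimide, AgNO3 (cat.), acetone, rt
Reagents that add atoms: N-iodosuccinimide, O=C1CCC(=O)N1I
Why: Silver-catalysed iodination of a terminal alkyne gives the 1-iodoalkyne needed for chromium insertion.

Step 12
Reactants: 19 O13-(3-iodoprop-2-ynyl) ether
Product: 20 C3 aldehyde of 19
Conditions: (COCl)2, DMSO, CH2Cl2, −78 to −40 °C; Et3N
Reagents that add atoms: none
Why: Swern conditions cleave and oxidise a primary triethylsilyl ether directly to the aldehyde, while secondary triethylsilyl ethers are known to survive.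

Step 13
Reactants: 20 C3 aldehyde of 19
Product: 21 13-membered 6-oxa macrocyclic propargylic alcohol (8R; both C3 epimers)
Conditions: CrCl2 (excess), NiCl2 (cat.), THF, rt, slow addition at high dilution
Reagents that add atoms: none
Why: Intramolecular Nozaki–Hiyama–Kishi reaction: divalent chromium inserts into the C–I bond and the alkynylchromium adds only to the aldehyde, closing the 13-membered ring at C3–C4. The C3 epimers are carried on together because the next step removes that stereocentre.

Step 14
Reactants: 21 13-membered 6-oxa macrocyclic propargylic alcohol (8R; both C3 epimers)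
Product: 22 macrocyclic ynone (C3 ketone; 8R)
Conditions: Dess–Martin periodinane, NaHCO3, CH2Cl2, 0 °C to rt
Reagents that add atoms: none
Why: Buffered hypervalent-iodine oxidation of a propargylic alcohol; no base is present that could isomerise the γ-alkoxy ynone to an allenone.

Step 15
Reactants: 22 macrocyclic ynone (C3 ketone; 8R)
Product: 23 (3S,8R) macrocyclic propargylic alcohol
Conditions: Ru[(S,S)-TsNCHPhCHPhNH](p-cymene) (cat.), i-PrOH, rt
Reagents that add atoms: none
Why: Noyori asymmetric transfer hydrogenation of an alkyl alkynyl ketone under base-free conditions; the catalyst distinguishes the alkynyl from the alkyl side and should give the 3S carbinol under reagent control.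

Step 16
Reactants: 23 (3S,8R) macrocyclic propargylic alcohol
Product: 24 (3S,8R) C4-tributylstannyl macrocyclic alkene (tin cis to C6)
Conditions: Bu3SnH, [Cp*RuCl]4 (cat.), CH2Cl2, rt
Reagents that add atoms: tributyltin hydride, CCCC[SnH](CCCC)CCCC
Why: Ruthenium-catalysed trans-hydrostannation directed by the free propargylic hydroxyl places tin on the proximal carbon C4 and H on C5 from the opposite side, giving the ring-trans alkene with tin cis to C6.

Step 17
Reactants: 24 (3S,8R) C4-tributylstannyl macrocyclic alkene (tin cis to C6)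
Product: 25 methyl ester of the macrocyclic Z-enoate with free C3 hydroxyl (3S,8R)
Conditions: Pd(OAc)2 (cat.), AsPh3, 1,4-benzoquinone, CF3CO2H (cat.), CO (1 atm), MeOH, rt
Reagents that add atoms: carbon monoxide, [C-]#[O+]; methanol, CO
Why: Hydroxyl-assisted oxidative methoxycarbonylation of an alkenylstannane (transmetalation to divalent palladium, CO insertion, methanolysis, reoxidation by benzoquinone) proceeds with retention, so the ester is cis to C6.

Step 18
Reactants: 25 methyl ester of the macrocyclic Z-enoate with free C3 hydroxyl (3S,8R)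
Product: 26 13-membered 6-oxa macrocyclic dienoate with C3 and C8 triethylsilyl ethers (3S,8R)
Conditions: Et3SiOTf, 2,6-lutidine, CH2Cl2, −78 °C
Reagents that add atoms: triethylsilyl trifluoromethanesulfonate, CC[Si](CC)(CC)OS(=O)(=O)C(F)(F)F
Why: Silyl triflate silylation of a hindered allylic alcohol; a silyloxy group is a poor leaving group and should tolerate the neighbouring dienolate.

Step 19
Reactants: 26 13-membered 6-oxa macrocyclic dienoate with C3 and C8 triethylsilyl ethers (3S,8R)
Product: 29 ten-membered butenolide (3S,6R,7R,8R) with the 3-(4-methoxybenzyloxy)prop-1-en-2-yl group on C7, via lithium dienolate 27 (not isolated), via ring-contracted lithium alkoxide 28 (not isolated)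
Conditions: LiN(SiMe3)2, THF, −78 to −20 °C; aq. NH4Cl
Reagents that add atoms: none
Why: Proposed new method: LiN(SiMe3)2 removes a C6 proton, which is γ to the ester, syn to its carbonyl across the Z C4=C5 bond and α to the ether oxygen, giving the extended dienolate 27; its C6 terminus adds to C7 through a five-membered envelope transition state while O6–C13 breaks and the alkene moves to C11=C13, a [2,3]-Wittig shift whose closest known relatives are the ring contraction of 13-membered diallylic and propargylic allylic ethers to cyclodecenes and the ester dienolate [2,3]-Wittig rearrangement. The ten-membered carbocycle is formed by contraction of the 13-membered ring through this five-membered cyclic transition state, not by end-to-end closure. The alkoxide 28 is held cis to the ester across the re-formed C4=C5 bond and closes the butenolide by 5-exo-trig acyl substitution with loss of methoxide. C7 is controlled by C8: with H8 eclipsing C7=C11 to avoid allylic 1,3-strain with C13, the triethylsilyloxy group covers one face and C6, tethered through C9, adds to the other. C6 is controlled by the ring-cis allyl ether geometry and the tether, which place C5 exo on the envelope and gauche to C8. The step needs γ- over α-reactivity of the dienolate and a [2,3] over a [1,2] or Claisen-type shift; only C6 carries the ether oxygen and the ring holds it over C7, and low temperature favours the concerted five-membered path. The poor leaving-group ability of the C3 silyloxy group is relied on to prevent β-elimination from the dienolate.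

Step 20
Reactants: 29 ten-membered butenolide (3S,6R,7R,8R) with the 3-(4-methoxybenzyloxy)prop-1-en-2-yl group on C7
Product: 30 C12 allylic alcohol of 29
Conditions: DDQ, CH2Cl2/pH 7 buffer, 0 °C
Reagents that add atoms: none
Why: Oxidative cleavage of the PMB ether by benzylic hydride abstraction; silyl ethers and the unactivated alkenes are not touched.

Step 21
Reactants: 30 C12 allylic alcohol of 29
Product: 31 C3,C8,C12-triol with C14 tert-butyldiphenylsilyl ether
Conditions: PPTS, MeOH, 0 °C to rt
Reagents that add atoms: none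
Why: Mild acid methanolysis removes the two secondary triethylsilyl ethers, while the far more acid-stable primary tert-butyldiphenylsilyl ether remains.

Step 22
Reactants: 31 C3,C8,C12-triol with C14 tert-butyldiphenylsilyl ether
Product: 34 C14-silylated 3-hydroxy bis-lactone, via hydroxy enal 32 (not isolated), via lactol 33 (not isolated)
Conditions: TEMPO (cat.), PhI(OAc)2, CH2Cl2, rt
Reagents that add atoms: none
Why: Oxidative lactonisation of a 1,4-diol: the oxoammonium oxidant takes the primary allylic alcohol first, the enal is trapped by the C8 hydroxyl as a five-membered lactol, and a second oxidation gives the α-methylene lactone.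

Step 23
Reactants: 34 C14-silylated 3-hydroxy bis-lactone
Product: 35 C14-silylated target (C3 isobutyrate)
Conditions: (i-PrCO)2O, pyridine, DMAP (cat.), CH2Cl2, 0 °C
Reagents that add atoms: isobutyric anhydride, CC(C)C(=O)OC(=O)C(C)C
Why: DMAP-catalysed acylation of the only remaining hydroxyl; weak base and low temperature protect the acidic C6–H and the methylene lactone.

Step 24
Reactants: 35 C14-silylated target (C3 isobutyrate)
Product: 36 target compound (3S,6R,7S,8R)
Conditions: HF·pyridine, THF/pyridine, 0 °C to rt
Reagents that add atoms: none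
Why: Buffered fluoride cleavage of the silyl ether; the non-basic medium spares both lactones and the ester.

## Compound list

1 | but-2-yne-1,4-diol | OCC#CCO | starting material
2 | 4-(tert-butyldiphenylsilyloxy)but-2-yn-1-ol | OCC#CCO[Si](c1ccccc1)(c1ccccc1)C(C)(C)C | intermediate
3 | cyclic sodium vinylalanate from 2 (Al on C10 and O8, two 2-methoxyethoxy ligands) | [Na+].COCCO[Al-]1(OCCOC)OCC=C1CO[Si](c1ccccc1)(c1ccccc1)C(C)(C)C | intermediate
4 | (Z)-4-(tert-butyldiphenylsilyloxy)-3-iodobut-2-en-1-ol | OC/C=C(\I)CO[Si](c1ccccc1)(c1ccccc1)C(C)(C)C | intermediate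
5 | prop-2-en-1-ol (allyl alcohol) | C=CCO | starting material
6 | prop-2-en-1-yl 2,2-dimethylpropanoate | C=CCOC(=O)C(C)(C)C | intermediate
7 | 3-(9-borabicyclo[3.3.1]nonan-9-yl)propyl 2,2-dimethylpropanoate | CC(C)(C)C(=O)OCCCB1C2CCCC1CCC2 | intermediate
8 | (E)-4-[(tert-butyldiphenylsilyloxy)methyl]-6-hydroxyhex-4-en-1-yl 2,2-dimethylpropanoate (C1 cis to C8) | OC/C=C(\CCCOC(=O)C(C)(C)C)CO[Si](c1ccccc1)(c1ccccc1)C(C)(C)C | intermediate
9 | (E)-4-[(tert-butyldiphenylsilyloxy)methyl]-6-oxohex-4-en-1-yl 2,2-dimethylpropanoate | O=C/C=C(\CCCOC(=O)C(C)(C)C)CO[Si](c1ccccc1)(c1ccccc1)C(C)(C)C | intermediate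
10 | 1-methoxy-4-[(prop-2-yn-1-yloxy)methyl]benzene | C#CCOCc1ccc(OC)cc1 | starting material
11 | (4E,6R)-4-[(tert-butyldiphenylsilyloxy)methyl]-6-hydroxy-9-(4-methoxybenzyloxy)non-4-en-7-yn-1-yl 2,2-dimethylpropanoate | COc1ccc(COCC#C[C@H](O)/C=C(\CCCOC(=O)C(C)(C)C)CO[Si](c2ccccc2)(c2ccccc2)C(C)(C)C)cc1 | intermediate
12 | cyclic disodium vinylalanate from 11 (Al on C11 and O8; C3 alkoxide) | [Na+].[Na+].COCCO[Al-]1(OCCOC)O[C@H](/C=C(\CCC[O-])CO[Si](c2ccccc2)(c2ccccc2)C(C)(C)C)C=C1COCc1ccc(OC)cc1 | intermediate
13 | (2Z,4R,5E)-6-[(tert-butyldiphenylsilyloxy)methyl]-2-iodo-1-(4-methoxybenzyloxy)nona-2,5-diene-4,9-diol (iodine on C11 cis to C8) | COc1ccc(COC/C(I)=C/[C@H](O)/C=C(\CCCO)CO[Si](c2ccccc2)(c2ccccc2)C(C)(C)C)cc1 | intermediate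
14 | 4,9-bis(triethylsilyl) ether of 13 (8R in germacrane numbering) | COc1ccc(COC/C(I)=C/[C@H](O[Si](CC)(CC)CC)/C=C(\CCCO[Si](CC)(CC)CC)CO[Si](c2ccccc2)(c2ccccc2)C(C)(C)C)cc1 | intermediate
15 | (tributylstannyl)methanol | CCCC[Sn](CCCC)(CCCC)CO | starting material
16 | (2E,4R,5E)-6-[(tert-butyldiphenylsilyloxy)methyl]-2-[(4-methoxybenzyloxy)methyl]-4,9-bis(triethylsilyloxy)nona-2,5-dien-1-ol (C13 hydroxymethyl cis to C8) | COc1ccc(COC/C(CO)=C/[C@H](O[Si](CC)(CC)CC)/C=C(\CCCO[Si](CC)(CC)CC)CO[Si](c2ccccc2)(c2ccccc2)C(C)(C)C)cc1 | intermediate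
17 | 3-bromoprop-1-yne (propargyl bromide) | C#CCBr | starting material
18 | O13-propargyl ether of 16 (8R) | C#CCOC/C(COCc1ccc(OC)cc1)=C\[C@H](O[Si](CC)(CC)CC)/C=C(\CCCO[Si](CC)(CC)CC)CO[Si](c1ccccc1)(c1ccccc1)C(C)(C)C | intermediate
19 | O13-(3-iodoprop-2-ynyl) ether (8R) | IC#CCOC/C(COCc1ccc(OC)cc1)=C\[C@H](O[Si](CC)(CC)CC)/C=C(\CCCO[Si](CC)(CC)CC)CO[Si](c1ccccc1)(c1ccccc1)C(C)(C)C | intermediate
20 | C3 aldehyde of 19 (8R) | IC#CCOC/C(COCc1ccc(OC)cc1)=C\[C@H](O[Si](CC)(CC)CC)/C=C(\CCC=O)CO[Si](c1ccccc1)(c1ccccc1)C(C)(C)C | intermediate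
21 | 13-membered 6-oxa macrocyclic propargylic alcohol, ring O6–C13–C11=C7–C8–C9=C10–C1–C2–C3–C4≡C5–C6, 8R, both C3 epimers | C1#CCOC/C(COCc2ccc(OC)cc2)=C\[C@H](O[Si](CC)(CC)CC)/C=C(/CO[Si](c2ccccc2)(c2ccccc2)C(C)(C)C)CCC1O | intermediate
22 | macrocyclic ynone (C3 ketone, 8R) | C1#CCOC/C(COCc2ccc(OC)cc2)=C\[C@H](O[Si](CC)(CC)CC)/C=C(/CO[Si](c2ccccc2)(c2ccccc2)C(C)(C)C)CCC1=O | intermediate
23 | (3S,8R) macrocyclic propargylic alcohol | C1#CCOC/C(COCc2ccc(OC)cc2)=C\[C@H](O[Si](CC)(CC)CC)/C=C(/CO[Si](c2ccccc2)(c2ccccc2)C(C)(C)C)CC[C@@H]1O | intermediate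
24 | (3S,8R) C4-tributylstannyl macrocyclic alkene (tin cis to C6, ring-trans C4=C5) | CCCC[Sn](CCCC)(CCCC)/C1=C\COC/C(COCc2ccc(OC)cc2)=C\[C@H](O[Si](CC)(CC)CC)/C=C(/CO[Si](c2ccccc2)(c2ccccc2)C(C)(C)C)CC[C@@H]1O | intermediate
25 | methyl ester of the macrocyclic Z-enoate with free C3 hydroxyl (3S,8R; ester cis to C6) | COC(=O)/C1=C\COC/C(COCc2ccc(OC)cc2)=C\[C@H](O[Si](CC)(CC)CC)/C=C(/CO[Si](c2ccccc2)(c2ccccc2)C(C)(C)C)CC[C@@H]1O | intermediate
26 | 13-membered 6-oxa macrocyclic dienoate, C3 and C8 triethylsilyl ethers, C12 PMB ether, C14 tert-butyldiphenylsilyl ether (3S,8R) | COC(=O)/C1=C\COC/C(COCc2ccc(OC)cc2)=C\[C@H](O[Si](CC)(CC)CC)/C=C(/CO[Si](c2ccccc2)(c2ccccc2)C(C)(C)C)CC[C@@H]1O[Si](CC)(CC)CC | intermediate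
27 | lithium dienolate of 26 (C15=C4–C5=C6) | [Li+].COC([O-])=C1C=COC/C(COCc2ccc(OC)cc2)=C\[C@H](O[Si](CC)(CC)CC)/C=C(/CO[Si](c2ccccc2)(c2ccccc2)C(C)(C)C)CC[C@@H]1O[Si](CC)(CC)CC | intermediate
28 | ring-contracted lithium C6 alkoxide, ten-membered ring with methyl ester on C4 | [Li+].C=C(COCc1ccc(OC)cc1)[C@H]1[C@H](O[Si](CC)(CC)CC)/C=C(/CO[Si](c2ccccc2)(c2ccccc2)C(C)(C)C)CC[C@H](O[Si](CC)(CC)CC)/C(C(=O)OC)=C/[C@H]1[O-] | intermediate
29 | ten-membered butenolide (3S,6R,7R,8R), C7 3-(4-methoxybenzyloxy)prop-1-en-2-yl, C3 and C8 triethylsilyl ethers | C=C(COCc1ccc(OC)cc1)[C@H]1[C@H](O[Si](CC)(CC)CC)/C=C(/CO[Si](c2ccccc2)(c2ccccc2)C(C)(C)C)CC[C@H](O[Si](CC)(CC)CC)C2=C[C@H]1OC2=O | intermediate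
30 | C12 allylic alcohol of 29 | C=C(CO)[C@H]1[C@H](O[Si](CC)(CC)CC)/C=C(/CO[Si](c2ccccc2)(c2ccccc2)C(C)(C)C)CC[C@H](O[Si](CC)(CC)CC)C2=C[C@H]1OC2=O | intermediate
31 | C3,C8,C12-triol with C14 tert-butyldiphenylsilyl ether (3S,6R,7S,8R) | C=C(CO)[C@H]1[C@H](O)/C=C(/CO[Si](c2ccccc2)(c2ccccc2)C(C)(C)C)CC[C@H](O)C2=C[C@H]1OC2=O | intermediate
32 | C12 enal of 31 | C=C(C=O)[C@H]1[C@H](O)/C=C(/CO[Si](c2ccccc2)(c2ccccc2)C(C)(C)C)CC[C@H](O)C2=C[C@H]1OC2=O | intermediate
33 | C12 lactol closed onto O8 | C=C1C(O)O[C@@H]2/C=C(/CO[Si](c4ccccc4)(c4ccccc4)C(C)(C)C)CC[C@H](O)C3=C[C@@H](OC3=O)[C@@H]12 | intermediate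
34 | C14-silylated 3-hydroxy bis-lactone (3S,6R,7S,8R) | C=C1C(=O)O[C@@H]2/C=C(/CO[Si](c4ccccc4)(c4ccccc4)C(C)(C)C)CC[C@H](O)C3=C[C@@H](OC3=O)[C@@H]12 | intermediate
35 | C14-silylated target, C3 isobutyrate | C=C1C(=O)O[C@@H]2/C=C(/CO[Si](c4ccccc4)(c4ccccc4)C(C)(C)C)CC[C@H](OC(=O)C(C)C)C3=C[C@@H](OC3=O)[C@@H]12 | intermediate
36 | target compound (3S,6R,7S,8R) | C=C1C(=O)O[C@@H]2/C=C(/CO)CC[C@H](OC(=O)C(C)C)C3=C[C@@H](OC3=O)[C@@H]12 | target

## Step count and risks

Total: 24 steps. Longest linear sequence: 23 steps (1, 2 and 4–24, from but-2-yne-1,4-diol).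

**Step 19 (key step, proposed new method).** Most likely failures are β-elimination of the C3 silyloxy group from the dienolate, a competing [1,2] or Claisen-type shift through C5, or attack on the wrong C7 face if the C8 rotamer with the silyloxy group in the alkene plane reacts. Fallback with known chemistry, from 23 back to 29: silylation of 23 gives the macrocyclic alkyne bis(triethylsilyl) ether F1. n-BuLi in THF at −78 °C deprotonates the propargylic C6 position and triggers the known [2,3]-Wittig ring contraction of a 13-membered propargylic allylic ether, giving the cyclodecenynol F2. Hydroxyl-directed trans-hydroalumination with NaAlH2(OCH2CH2OMe)2 and iodination gives the C4 iodo allylic alcohol F3. Carbonylative lactonisation (PdCl2(PPh3)2, CO, Et3N) closes the butenolide and gives 29.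

**Step 13.** The ring closure may lose to intermolecular addition or to protonation of the alkynylchromium, because a 13-membered ring with three rigid unsaturations pays a high entropic price. Fallback by ring-closing alkyne metathesis, from 16 back to 23: alkylation of 16 with 1-bromobut-2-yne gives the but-2-ynyl ether F4. Swern oxidation gives the aldehyde F5. ProPhenol/Me2Zn addition of propyne to the Re face gives the (3S)-propynyl carbinol F6, and silylation gives its trimethylsilyl ether F7. Mo(≡CC6H4OMe-4)(OSiPh3)3 in toluene closes the macrocyclic alkyne F8, and K2CO3 in methanol removes the trimethylsilyl group to give 23.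

**Step 6.** Facial selectivity may be poor because the enal has no α-substituent. Fallback from 9 back to 11: addition of the lithium acetylide of 10 gives the racemic carbinol F9, MnO2 oxidation gives the alkenyl alkynyl ketone F10, and Corey–Bakshi–Shibata reduction with the oxazaborolidine enantiomer that treats the alkynyl group as the small substituent gives 11.

**Step 17.** Protodestannylation may compete with transmetalation, and the acid additive may remove the C8 silyl group (step 18 would restore it). Fallback from 24 back to 25: iododestannylation with I2 gives the C4 iodide F11, and methoxycarbonylation with zerovalent palladium (Pd(PPh3)4, CO, MeOH, Et3N) gives 25.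

**Step 22.** The oxidant may also attack the secondary allylic C3 or C8 hydroxyl before the lactol forms. Fallback from 30 back to 34, with both secondary alcohols still silylated: MnO2 oxidation of 30 gives the enal F12. Pinnick oxidation (NaClO2, NaH2PO4, 2-methylbut-2-ene) gives the acrylic acid F13. HF·pyridine removes both triethylsilyl groups and the C8 hydroxy acid lactonises to 34.

## Further compounds

F1 | step 19 | 3,8-bis(triethylsilyl) ether of macrocyclic alkyne 23 | C1#CCOC/C(COCc2ccc(OC)cc2)=C\[C@H](O[Si](CC)(CC)CC)/C=C(/CO[Si](c2ccccc2)(c2ccccc2)C(C)(C)C)CC[C@@H]1O[Si](CC)(CC)CC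
F2 | step 19 | ten-membered cyclodecenynol (C4≡C5 in the ring, 6-hydroxy, C7 3-(4-methoxybenzyloxy)prop-1-en-2-yl) | C=C(COCc1ccc(OC)cc1)[C@H]1[C@H](O[Si](CC)(CC)CC)/C=C(/CO[Si](c2ccccc2)(c2ccccc2)C(C)(C)C)CC[C@H](O[Si](CC)(CC)CC)C#C[C@H]1O
F3 | step 19 | C4 iodo allylic alcohol of the ten-membered ring (iodine cis to C6) | C=C(COCc1ccc(OC)cc1)[C@H]1[C@H](O[Si](CC)(CC)CC)/C=C(/CO[Si](c2ccccc2)(c2ccccc2)C(C)(C)C)CC[C@H](O[Si](CC)(CC)CC)/C(I)=C/[C@H]1O
F4 | step 13 | O13-(but-2-ynyl) ether of 16 | CC#CCOC/C(COCc1ccc(OC)cc1)=C\[C@H](O[Si](CC)(CC)CC)/C=C(\CCCO[Si](CC)(CC)CC)CO[Si](c1ccccc1)(c1ccccc1)C(C)(C)C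
F5 | step 13 | C3 aldehyde of F4 | CC#CCOC/C(COCc1ccc(OC)cc1)=C\[C@H](O[Si](CC)(CC)CC)/C=C(\CCC=O)CO[Si](c1ccccc1)(c1ccccc1)C(C)(C)C
F6 | step 13 | (3S)-prop-1-ynyl carbinol from F5 | CC#CCOC/C(COCc1ccc(OC)cc1)=C\[C@H](O[Si](CC)(CC)CC)/C=C(\CC[C@H](O)C#CC)CO[Si](c1ccccc1)(c1ccccc1)C(C)(C)C
F7 | step 13 | C3 trimethylsilyl ether of F6 | CC#CCOC/C(COCc1ccc(OC)cc1)=C\[C@H](O[Si](CC)(CC)CC)/C=C(\CC[C@H](O[Si](C)(C)C)C#CC)CO[Si](c1ccccc1)(c1ccccc1)C(C)(C)C
F8 | step 13 | macrocyclic alkyne with C3 trimethylsilyl ether | C1#CCOC/C(COCc2ccc(OC)cc2)=C\[C@H](O[Si](CC)(CC)CC)/C=C(/CO[Si](c2ccccc2)(c2ccccc2)C(C)(C)C)CC[C@@H]1O[Si](C)(C)C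
F9 | step 6 | racemic carbinol of the constitution of 11 | COc1ccc(COCC#CC(O)/C=C(\CCCOC(=O)C(C)(C)C)CO[Si](c2ccccc2)(c2ccccc2)C(C)(C)C)cc1
F10 | step 6 | alkenyl alkynyl ketone (C8 ketone) | COc1ccc(COCC#CC(=O)/C=C(\CCCOC(=O)C(C)(C)C)CO[Si](c2ccccc2)(c2ccccc2)C(C)(C)C)cc1
F11 | step 17 | C4 iodo macrocyclic alkene (iodine cis to C6) | I/C1=C\COC/C(COCc2ccc(OC)cc2)=C\[C@H](O[Si](CC)(CC)CC)/C=C(/CO[Si](c2ccccc2)(c2ccccc2)C(C)(C)C)CC[C@@H]1O
F12 | step 22 | C12 enal of 30 | C=C(C=O)[C@H]1[C@H](O[Si](CC)(CC)CC)/C=C(/CO[Si](c2ccccc2)(c2ccccc2)C(C)(C)C)CC[C@H](O[Si](CC)(CC)CC)C2=C[C@H]1OC2=O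
F13 | step 22 | C12 acrylic acid | C=C(C(=O)O)[C@H]1[C@H](O[Si](CC)(CC)CC)/C=C(/CO[Si](c2ccccc2)(c2ccccc2)C(C)(C)C)CC[C@H](O[Si](CC)(CC)CC)C2=C[C@H]1OC2=O
A1 | alternative 1 | C3-hydroxy C14-silylated bis-lactone macrocycle | C=C1C(=O)O[C@@H]2/C=C(/CO[Si](C)(C)C(C)(C)C)CC[C@H](O)C3=C[C@@H](OC3=O)[C@@H]12
A2 | alternative 1 | seco aldehyde with α-iodobutenolide | C=C1C(=O)O[C@H](/C=C(/CO[Si](C)(C)C(C)(C)C)CCC=O)[C@H]1[C@@H]1OC(=O)C(I)=C1
A3 | alternative 2 | ten-membered triene with C8 hydroxyl | O[C@@H]1/C=C(/CO[Si](c2ccccc2)(c2ccccc2)C(C)(C)C)CC[C@H](O[Si](C)(C)C(C)(C)C)/C(COCc2ccc(OC)cc2)=C/[C@@H](O[Si](C)(C)C(C)(C)C)[C@H]1C(=C)COCc1ccc(OC)cc1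
A4 | alternative 2 | 11-membered cyclic sulfone (sulfur between C9 and C10) | O[C@@H]1CS(=O)(=O)C(CO[Si](c2ccccc2)(c2ccccc2)C(C)(C)C)CC[C@H](O[Si](C)(C)C(C)(C)C)/C(COCc2ccc(OC)cc2)=C/[C@@H](O[Si](C)(C)C(C)(C)C)[C@H]1C(=C)COCc1ccc(OC)cc1
A5 | alternative 3 | C14-silylated target | C=C1C(=O)O[C@@H]2/C=C(/CO[Si](C)(C)C(C)(C)C)CC[C@H](OC(=O)C(C)C)C3=C[C@@H](OC3=O)[C@@H]12
A6 | alternative 3 | 11-membered macrolactone with C4 methylene and C6 vinyl | C=C1C(=O)O[C@@H]2/C=C(/CO[Si](C)(C)C(C)(C)C)CC[C@H](OC(=O)C(C)C)C(=C)C(=O)O[C@H](C=C)[C@@H]12
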